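**Retrosynthetic overview**
1. End game: target 28 ⇐ desilylation of diacetate 27 ⇐ trans-diaxial 6β,7α-diol 25 (made single-enantiomer by catalytic enantioselective acetylation) ⇐ C6 reduction and C7 enolate hydroxylation of labd-8-en-6-one 22 ⇐ deconjugation and C5 equilibration of labd-7-en-6-one 20.
2. Key disconnection: ring B of 20 is cut across C5–C6 and C9–C10 into the ring-A alkenyllithium 16 (C5=C10, from 2,2,6-trimethylcyclohexanone) and cyclobutenone 15, which carries C6–C9, the C8 methyl and the whole C11–C16 chain. A 1,2-addition, 4π ring opening and 6π ring closure join them in one operation.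
3. Enabling feature: ring B is a cyclohexene joined to ring A only through the C5–C10 bond, and its C6(O)–C7–C8(CH3)–C9(chain) edge is a contiguous four-carbon unit with oxygen on C6. A C6 ketone with a C7=C8 alkene is exactly what a 3-oxidohexatriene electrocyclisation delivers, and C5 (α to C6=O) and C9 (γ) stay adjustable afterwards.
4. Cyclobutenone 15: ketene [2+2] of acid chloride 11 with ethoxyacetylene, then MeLi addition and acidic carbonyl transposition. Acid 9 comes from hex-5-yn-1-ol by Zr-catalysed carboalumination, which fixes the 13E alkene.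
5. Ring order: ring A (bought), then the temporary cyclobutene ring, then ring B (key step).

Key step: step 9

**Remarks on the chemistry**
- Labdane numbering is used: ring A = C1–C5 and C10; ring B = C5–C10; C4 carries C18 and C19, C8 carries C17, C10 carries C20, and C9 carries the chain C11–C12–C13(C16)=C14–C15(O).
- Compounds 13–15 are racemic at the cyclobutene CH (that centre is destroyed in step 9). Compounds 17–25 are racemic and are drawn and named as the enantiomer that leads to the target.
- Assumption: the sense of the kinetic resolution in step 13 cannot be predicted for this scaffold. The catalyst antipode that acetylates the (5S,6S,7S,10S)-diol faster is to be fixed in a trial on racemic 25; the step is written for (R)-BTM.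

**Route**

Step 1
Reactants: 1 2,2,6-trimethylcyclohexanone
Product: 2 2,2,6-trimethylcyclohexanone 2,4,6-triisopropylbenzenesulfonylhydrazone
Conditions: 2,4,6-triisopropylbenzenesulfonyl hydrazide, conc. HCl (cat.), MeCN, rt
Reagents that add atoms: 2,4,6-triisopropylbenzenesulfonyl hydrazide, CC(C)c1cc(C(C)C)c(S(=O)(=O)NN)c(C(C)C)c1
Why: Acid-catalysed hydrazone formation; the ketone has a single α-hydrogen (on the future C10), so the later Shapiro reaction can only give the C5=C10 alkenyllithium.

Step 2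
Reactants: 3 hex-5-yn-1-ol
Product: 4 tert-butyl(hex-5-yn-1-yloxy)dimethylsilane
Conditions: TBSCl, imidazole, DMF, rt
Reagents that add atoms: tert-butyldimethylsilyl chloride, CC(C)(C)[Si](C)(C)Cl
Why: Standard silylation of a primary alcohol, which masks the future carboxyl terminus during the organoaluminium step.

Step 3
Reactants: 4 tert-butyl(hex-5-yn-1-yloxy)dimethylsilane
Product: 6 (E)-7-(tert-butyldimethylsilyloxy)-3-methylhept-2-en-1-ol, via alkenylalane 5 (not isolated)
Conditions: Al(CH3)3, Zr(C5H5)2Cl2 (cat.), CH2Cl2, 0 °C → rt; then n-BuLi, THF, −78 °C; (CH2O)n, −78 °C → rt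
Reagents that add atoms: trimethylaluminium, C[Al](C)C; paraformaldehyde (as formaldehyde), C=O
Why: Negishi zirconium-catalysed carboalumination adds CH3 and Al syn across the terminal alkyne (methyl to the internal carbon), and the alanate is hydroxymethylated with retention, which should fix the 13E trisubstituted alkene.

Step 4
Reactants: 6 (E)-7-(tert-butyldimethylsilyloxy)-3-methylhept-2-en-1-ol
Product: 7 (E)-7-(tert-butyldimethylsilyloxy)-1-(tert-butyldiphenylsilyloxy)-3-methylhept-2-ene
Conditions: TBDPSCl, imidazole, DMF, rt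
Reagents that add atoms: tert-butyldiphenylsilyl chloride, CC(C)(C)[Si](Cl)(c1ccccc1)c1ccccc1
Why: Silylation of the allylic alcohol with the more robust TBDPS group, which has to survive acid, organolithium, alkoxide and hydride steps up to step 15.

Step 5
Reactants: 7 (E)-7-(tert-butyldimethylsilyloxy)-1-(tert-butyldiphenylsilyloxy)-3-methylhept-2-ene
Product: 8 (E)-7-(tert-butyldiphenylsilyloxy)-5-methylhept-5-en-1-ol
Conditions: PPTS (cat.), MeOH, rt
Reagents that add atoms: none
Why: Mild acid-catalysed methanolysis should cleave the primary TBS ether selectively while the bulkier TBDPS ether stays (selective desilylation).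

Step 6
Reactants: 8 (E)-7-(tert-butyldiphenylsilyloxy)-5-methylhept-5-en-1-ol
Product: 9 (E)-7-(tert-butyldiphenylsilyloxy)-5-methylhept-5-enoic acid
Conditions: TEMPO (cat.), PhI(OAc)2, MeCN/H2O, rt
Reagents that add atoms: water, O
Why: Oxoammonium-mediated oxidation of the primary alcohol through the aldehyde hydrate to the acid; the conditions tolerate the trisubstituted alkene and the silyl ether.

Step 7
Reactants: 9 (E)-7-(tert-butyldiphenylsilyloxy)-5-methylhept-5-enoic acid; 10 ethoxyacetylene
Product: 13 3-ethoxy-4-[(E)-5-(tert-butyldiphenylsilyloxy)-3-methylpent-3-en-1-yl]cyclobut-2-en-1-one (racemic), via acid chloride 11 (not isolated), via ketene 12 (not isolated)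
Conditions: (COCl)2, DMF (cat.), CH2Cl2, 0 °C → rt, evaporate; then 10 (excess), Et3N, Et2O, 0 °C → rt
Reagents that add atoms: none
Why: Dehydrochlorination gives the monoalkylketene, which should undergo regioselective [2+2] cycloaddition with the electron-rich alkyne (its CH terminus bonds to the ketene carbonyl carbon) to give the 3-ethoxycyclobutenone; the remote alkene is too short-tethered to compete.

Step 8
Reactants: 13 3-ethoxy-4-[(E)-5-(tert-butyldiphenylsilyloxy)-3-methylpent-3-en-1-yl]cyclobut-2-en-1-one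
Product: 15 3-methyl-4-[(E)-5-(tert-butyldiphenylsilyloxy)-3-methylpent-3-en-1-yl]cyclobut-2-en-1-one (racemic), via lithium alkoxide 14 (not isolated)
Conditions: MeLi, Et2O, −78 °C; then 1 M aq. HCl, THF, 0 °C
Reagents that add atoms: methyllithium, [Li]C; water, O
Why: 1,2-Addition of MeLi to the vinylogous ester carbonyl, then acid-induced loss of water and enol ether hydrolysis (Stork–Danheiser-type carbonyl transposition), should place the methyl on the ring alkene (future C8/C17) and the carbonyl on the former C–OEt carbon (future C6).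

Step 9
Reactants: 2 2,2,6-trimethylcyclohexanone 2,4,6-triisopropylbenzenesulfonylhydrazone; 15 3-methyl-4-[(E)-5-(tert-butyldiphenylsilyloxy)-3-methylpent-3-en-1-yl]cyclobut-2-en-1-one
Product: 20 (±)-15-(tert-butyldiphenylsilyloxy)labda-7,13E-dien-6-one (9β side chain; both C5 epimers), via alkenyllithium 16 (not isolated), via lithium cyclobutenolate 17 (not isolated), via lithium trienolate 18 (not isolated), via lithium dienolate 19 (not isolated)
Conditions: 2, n-BuLi (2.1 equiv), THF/hexane, −78 → 0 °C; then 15, THF, −78 °C → rt (gentle warming if closure is slow); H2O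
Reagents that add atoms: none
Why: The Shapiro-derived alkenyllithium 16 adds 1,2 to the strained cyclobutenone anti to its side chain (C5–C6 bond); alkoxide 17 then undergoes oxyanion-accelerated conrotatory 4π ring opening with the oxide rotating outward, which puts the cyclohexenyl group cis to C8 in trienolate 18, and disrotatory 6π electrocyclisation forms C9–C10 to give dienolate 19, protonated at C5 on work-up. The closest known reaction type is the two-carbon ring expansion of cyclobutenones by alkenyllithium reagents through 3-oxidohexatriene electrocyclisation, and closure at the methyl-bearing ring carbon has an analogy in the cis-β-ionone to 2H-pyran electrocyclisation. Ring B is closed in the 6π disrotatory mode, and the cyclobutene is only a temporary ring. The quaternary C10 is formed without external bias, hence as a racemate (resolved in step 13); C9 is set cis to the C10 methyl by the disrotatory motion of the two inward groups but is erased in step 10, and C5 arises by enolate protonation and is settled in step 10. The step needs 1,2-addition rather than conjugate addition or enolisation, which the ring strain at the carbonyl, the methyl on the β-carbon and the antiaromatic character of a cyclobutenone enolate should secure. It also needs the cis-triene, which the strong outward preference of the oxide guarantees.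

Step 10
Reactants: 20 (±)-15-(tert-butyldiphenylsilyloxy)labda-7,13E-dien-6-one
Product: 22 (±)-(5S,10S)-15-(tert-butyldiphenylsilyloxy)labda-8,13E-dien-6-one (5α-H), via potassium dienolate 21 (not isolated)
Conditions: KOt-Bu (excess), t-BuOH/THF, rt, argon; then inverse quench into cold aq. AcOH
Reagents that add atoms: none
Why: Thermodynamic γ-deprotonation at C9 gives the fully conjugated dienolate and kinetic α-protonation at C7 gives the β,γ-unsaturated ketone (base-mediated deconjugation, as for isophorone to β-isophorone), while under these equilibrating conditions C5 should settle as the trans-fused 5α-H epimer, the same face that protonation anti to the C10 methyl prefers.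

Step 11
Reactants: 22 (±)-(5S,10S)-15-(tert-butyldiphenylsilyloxy)labda-8,13E-dien-6-one
Product: 24 (±)-(5S,7S,10S)-7α-hydroxy-15-(tert-butyldiphenylsilyloxy)labda-8,13E-dien-6-one, via sodium dienolate 23 (not isolated)
Conditions: NaN(SiMe3)2, THF, −78 °C; then 2-(phenylsulfonyl)-3-phenyloxaziridine, −78 °C; AcOH, −78 °C
Reagents that add atoms: 2-(phenylsulfonyl)-3-phenyloxaziridine, O=S(=O)(c1ccccc1)N1OC1c1ccccc1
Why: Kinetic deprotonation of the doubly activated C7 methylene by the sodium amide gives the sodium dienolate, which the Davis oxaziridine should oxidise at its α-carbon (enolate α-hydroxylation) from the α-face, because the β-face of ring B is screened by the axial methyl groups on C10 and C4; this sets C7.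

Step 12
Reactants: 24 (±)-(5S,7S,10S)-7α-hydroxy-15-(tert-butyldiphenylsilyloxy)labda-8,13E-dien-6-one
Product: 25 (±)-(5S,6S,7S,10S)-15-(tert-butyldiphenylsilyloxy)labda-8,13E-diene-6β,7α-diol
Conditions: NaBH4, CeCl3·7H2O, MeOH, −40 → 0 °C
Reagents that add atoms: none
Why: Luche-type 1,2-reduction in which hydride should attack C6 from the α-face, since the β-face is blocked by the two syn-axial methyl groups on C4 and C10 (as in 6-oxo steroids), giving the axial 6β-alcohol trans-diaxial to the 7α-hydroxyl.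

Step 13
Reactants: 25 (±)-(5S,6S,7S,10S)-15-(tert-butyldiphenylsilyloxy)labda-8,13E-diene-6β,7α-diol
Product: 26 (5S,6S,7S,10S)-7α-acetoxy-15-(tert-butyldiphenylsilyloxy)labda-8,13E-dien-6β-ol
Conditions: (R)-benzotetramisole [(R)-BTM] (cat.), Ac2O (0.5 equiv), i-Pr2NEt, CHCl3, 0 °C, stopped just below half conversion
Reagents that add atoms: acetic anhydride, CC(=O)OC(C)=O
Why: Catalytic kinetic resolution by enantioselective acyl transfer should acetylate the allylic 7α-hydroxyl of one enantiomer only (the 6β-hydroxyl is too hindered to compete), so the (5S,6S,7S,10S) series is taken on as its 7-acetate and the antipodal diol is separated by chromatography.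

Step 14
Reactants: 26 (5S,6S,7S,10S)-7α-acetoxy-15-(tert-butyldiphenylsilyloxy)labda-8,13E-dien-6β-ol
Product: 27 (5S,6S,7S,10S)-6β,7α-diacetoxy-15-(tert-butyldiphenylsilyloxy)labda-8,13E-diene
Conditions: Ac2O, DMAP, Et3N, CH2Cl2, 40 °C
Reagents that add atoms: acetic anhydride, CC(=O)OC(C)=O
Why: DMAP-catalysed acylation under forcing conditions should esterify the hindered axial 6β-alcohol; the trans-diaxial arrangement rules out acyl migration.

Step 15
Reactants: 27 (5S,6S,7S,10S)-6β,7α-diacetoxy-15-(tert-butyldiphenylsilyloxy)labda-8,13E-diene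
Product: 28 (5S,6S,7S,10S)-6β,7α-diacetoxylabda-8,13E-dien-15-ol (CNP0187815.1)
Conditions: HF·pyridine, pyridine/THF, 0 °C → rt
Reagents that add atoms: none
Why: Fluoride-mediated cleavage of the primary silyl ether under buffered, non-basic conditions should leave both acetates and the allylic system untouched.

**Compound list**
1 | 2,2,6-trimethylcyclohexanone (racemic) | CC1CCCC(C)(C)C1=O | starting material
2 | 2,2,6-trimethylcyclohexanone 2,4,6-triisopropylbenzenesulfonylhydrazone | CC1CCCC(C)(C)C1=NNS(=O)(=O)c1c(C(C)C)cc(C(C)C)cc1C(C)C | intermediate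
3 | hex-5-yn-1-ol | C#CCCCCO | starting material
4 | tert-butyl(hex-5-yn-1-yloxy)dimethylsilane | C#CCCCCO[Si](C)(C)C(C)(C)C | intermediate
5 | [(1E)-6-(tert-butyldimethylsilyloxy)-2-methylhex-1-en-1-yl]dimethylalane | CC(C)(C)[Si](C)(C)OCCCC/C(C)=C/[Al](C)C | intermediate
6 | (E)-7-(tert-butyldimethylsilyloxy)-3-methylhept-2-en-1-ol | CC(C)(C)[Si](C)(C)OCCCC/C(C)=C/CO | intermediate
7 | (E)-7-(tert-butyldimethylsilyloxy)-1-(tert-butyldiphenylsilyloxy)-3-methylhept-2-ene | CC(C)(C)[Si](C)(C)OCCCC/C(C)=C/CO[Si](c1ccccc1)(c1ccccc1)C(C)(C)C | intermediate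
8 | (E)-7-(tert-butyldiphenylsilyloxy)-5-methylhept-5-en-1-ol | OCCCC/C(C)=C/CO[Si](c1ccccc1)(c1ccccc1)C(C)(C)C | intermediate
9 | (E)-7-(tert-butyldiphenylsilyloxy)-5-methylhept-5-enoic acid | OC(=O)CCC/C(C)=C/CO[Si](c1ccccc1)(c1ccccc1)C(C)(C)C | intermediate
10 | ethoxyacetylene | C#COCC | starting material
11 | (E)-7-(tert-butyldiphenylsilyloxy)-5-methylhept-5-enoyl chloride | ClC(=O)CCC/C(C)=C/CO[Si](c1ccccc1)(c1ccccc1)C(C)(C)C | intermediate
12 | (E)-7-(tert-butyldiphenylsilyloxy)-5-methylhepta-1,5-dien-1-one (ketene) | O=C=CCC/C(C)=C/CO[Si](c1ccccc1)(c1ccccc1)C(C)(C)C | intermediate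
13 | 3-ethoxy-4-[(E)-5-(tert-butyldiphenylsilyloxy)-3-methylpent-3-en-1-yl]cyclobut-2-en-1-one (racemic) | CCOC1=CC(=O)C1CC/C(C)=C/CO[Si](c1ccccc1)(c1ccccc1)C(C)(C)C | intermediate
14 | lithium 3-ethoxy-1-methyl-4-[(E)-5-(tert-butyldiphenylsilyloxy)-3-methylpent-3-en-1-yl]cyclobut-2-en-1-olate | CCOC1=CC(C)(O[Li])C1CC/C(C)=C/CO[Si](c1ccccc1)(c1ccccc1)C(C)(C)C | intermediate
15 | 3-methyl-4-[(E)-5-(tert-butyldiphenylsilyloxy)-3-methylpent-3-en-1-yl]cyclobut-2-en-1-one (racemic) | O=C1C=C(C)C1CC/C(C)=C/CO[Si](c1ccccc1)(c1ccccc1)C(C)(C)C | intermediate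
16 | (2,6,6-trimethylcyclohex-1-en-1-yl)lithium | [Li]C1=C(C)CCCC1(C)C | intermediate
17 | lithium 3-methyl-4-[(E)-5-(tert-butyldiphenylsilyloxy)-3-methylpent-3-en-1-yl]-1-(2,6,6-trimethylcyclohex-1-en-1-yl)cyclobut-2-en-1-olate (oxide cis to the side chain; racemic) | [Li]O[C@]1(C2=C(C)CCCC2(C)C)C=C(C)[C@@H]1CC/C(C)=C/CO[Si](c2ccccc2)(c2ccccc2)C(C)(C)C | intermediate
18 | lithium (1E,3Z,7E)-9-(tert-butyldiphenylsilyloxy)-3,7-dimethyl-1-(2,6,6-trimethylcyclohex-1-en-1-yl)nona-1,3,7-trien-1-olate | CC1=C(/C(O[Li])=C\C(C)=C/CC/C(C)=C/CO[Si](c2ccccc2)(c2ccccc2)C(C)(C)C)C(C)(C)CCC1 | intermediate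
19 | lithium (±)-15-(tert-butyldiphenylsilyloxy)labda-5,7,13E-trien-6-olate (9β side chain) | [Li]OC=1C=C(C)[C@H](CC/C(C)=C/CO[Si](c3ccccc3)(c3ccccc3)C(C)(C)C)[C@@]2(C)CCCC(C)(C)C=12 | intermediate
20 | (±)-15-(tert-butyldiphenylsilyloxy)labda-7,13E-dien-6-one (9β side chain, 10β methyl; C5 not defined, both epimers) | O=C1C=C(C)[C@H](CC/C(C)=C/CO[Si](c3ccccc3)(c3ccccc3)C(C)(C)C)[C@@]2(C)CCCC(C)(C)C12 | intermediate
21 | potassium (±)-15-(tert-butyldiphenylsilyloxy)labda-6,8,13E-trien-6-olate (5α-H) | [K]OC1=CC(C)=C(CC/C(C)=C/CO[Si](c3ccccc3)(c3ccccc3)C(C)(C)C)[C@@]2(C)CCCC(C)(C)[C@H]12 | intermediate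
22 | (±)-(5S,10S)-15-(tert-butyldiphenylsilyloxy)labda-8,13E-dien-6-one | O=C1CC(C)=C(CC/C(C)=C/CO[Si](c3ccccc3)(c3ccccc3)C(C)(C)C)[C@@]2(C)CCCC(C)(C)[C@H]12 | intermediate
23 | sodium (±)-15-(tert-butyldiphenylsilyloxy)labda-6,8,13E-trien-6-olate (5α-H) | [Na]OC1=CC(C)=C(CC/C(C)=C/CO[Si](c3ccccc3)(c3ccccc3)C(C)(C)C)[C@@]2(C)CCCC(C)(C)[C@H]12 | intermediate
24 | (±)-(5S,7S,10S)-7α-hydroxy-15-(tert-butyldiphenylsilyloxy)labda-8,13E-dien-6-one | O=C1[C@@H](O)C(C)=C(CC/C(C)=C/CO[Si](c3ccccc3)(c3ccccc3)C(C)(C)C)[C@@]2(C)CCCC(C)(C)[C@H]12 | intermediate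
25 | (±)-(5S,6S,7S,10S)-15-(tert-butyldiphenylsilyloxy)labda-8,13E-diene-6β,7α-diol | O[C@@H]1[C@@H](O)C(C)=C(CC/C(C)=C/CO[Si](c3ccccc3)(c3ccccc3)C(C)(C)C)[C@@]2(C)CCCC(C)(C)[C@H]12 | intermediate
26 | (5S,6S,7S,10S)-7α-acetoxy-15-(tert-butyldiphenylsilyloxy)labda-8,13E-dien-6β-ol | O[C@@H]1[C@@H](OC(C)=O)C(C)=C(CC/C(C)=C/CO[Si](c3ccccc3)(c3ccccc3)C(C)(C)C)[C@@]2(C)CCCC(C)(C)[C@H]12 | intermediate
27 | (5S,6S,7S,10S)-6β,7α-diacetoxy-15-(tert-butyldiphenylsilyloxy)labda-8,13E-diene | CC(=O)O[C@@H]1[C@@H](OC(C)=O)C(C)=C(CC/C(C)=C/CO[Si](c3ccccc3)(c3ccccc3)C(C)(C)C)[C@@]2(C)CCCC(C)(C)[C@H]12 | intermediate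
28 | (5S,6S,7S,10S)-6β,7α-diacetoxylabda-8,13E-dien-15-ol (CNP0187815.1) | CC(=O)O[C@@H]1[C@@H](OC(C)=O)C(C)=C(CC/C(C)=C/CO)[C@@]2(C)CCCC(C)(C)[C@H]12 | target

**Step count and risks**
Total step count: 15. Longest linear sequence: 14 (steps 2–15, from hex-5-yn-1-ol).

Steps most likely to fail:

1. Step 9. The 6π ring closure may stall, because bond formation at the fully substituted C10 terminus with the side chain turned inward is slow; work-up would then only protonate the open-chain trienolate. The fallback sets out from 2 and 15 under the same addition and ring-opening conditions, but the mixture is quenched cold to isolate (3Z,7E)-9-(tert-butyldiphenylsilyloxy)-3,7-dimethyl-1-(2,6,6-trimethylcyclohex-1-en-1-yl)nona-3,7-dien-1-one F1. This dienone is then closed by a cationic enone–alkene cyclisation with Al(CH3)Cl2 in CH2Cl2 at −78 → 0 °C: the C8=C9 alkene attacks C10 of the Lewis-acid-activated enone and a proton is lost. The fallback comes back to the route at 20; any 22 formed alongside is carried along, since step 10 converges both.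

2. Step 11. The enolate oxidation may be accompanied by transposition of the α-ketol through its enediol, or by loss of facial selectivity at C7. The fallback sets out from 22 and avoids a free α-ketol. The sodium dienolate 23, formed as in step 11, is brominated with N-bromosuccinimide at −78 °C to give (±)-7α-bromo-15-(tert-butyldiphenylsilyloxy)labda-8,13E-dien-6-one F2. Reduction with NaBH4 and CeCl3·7H2O gives the trans-diaxial bromohydrin (±)-7α-bromo-15-(tert-butyldiphenylsilyloxy)labda-8,13E-dien-6β-ol F3. K2CO3 in MeOH closes it to (±)-6β,7β-epoxy-15-(tert-butyldiphenylsilyloxy)labda-8,13E-diene F4. Acid-catalysed hydrolysis (HClO4 cat., aq. THF) should open the epoxide trans-diaxially at the allylic C7 from the α-face. The fallback comes back at 25.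

3. Step 13. The catalyst may discriminate too weakly between the enantiomers, because both flanks of the C7 carbinol are bulky. The fallback sets out from 25 and is a classical resolution. The 7-hydroxyl is esterified with (S)-2-methoxy-2-phenylacetic acid (DCC, DMAP, CH2Cl2) to give the diastereomers (5S,6S,7S,10S)-15-(tert-butyldiphenylsilyloxy)-6β-hydroxylabda-8,13E-dien-7α-yl (S)-2-methoxy-2-phenylacetate F5 and its (5R,6R,7R,10R) counterpart F6, which are separated by chromatography. Methanolysis of F5 (K2CO3, MeOH) gives the single-enantiomer diol (5S,6S,7S,10S)-15-(tert-butyldiphenylsilyloxy)labda-8,13E-diene-6β,7α-diol F7. Acetylation of both hydroxyls (Ac2O, DMAP, Et3N, 40 °C) comes back to the route at 27.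

**Further compounds**
F1 | step 9 | (3Z,7E)-9-(tert-butyldiphenylsilyloxy)-3,7-dimethyl-1-(2,6,6-trimethylcyclohex-1-en-1-yl)nona-3,7-dien-1-one | CC1=C(C(=O)C/C(C)=C\CC/C(C)=C/CO[Si](c2ccccc2)(c2ccccc2)C(C)(C)C)C(C)(C)CCC1
F2 | step 11 | (±)-7α-bromo-15-(tert-butyldiphenylsilyloxy)labda-8,13E-dien-6-one | O=C1[C@@H](Br)C(C)=C(CC/C(C)=C/CO[Si](c3ccccc3)(c3ccccc3)C(C)(C)C)[C@@]2(C)CCCC(C)(C)[C@H]12
F3 | step 11 | (±)-7α-bromo-15-(tert-butyldiphenylsilyloxy)labda-8,13E-dien-6β-ol | O[C@@H]1[C@@H](Br)C(C)=C(CC/C(C)=C/CO[Si](c3ccccc3)(c3ccccc3)C(C)(C)C)[C@@]2(C)CCCC(C)(C)[C@H]12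
F4 | step 11 | (±)-6β,7β-epoxy-15-(tert-butyldiphenylsilyloxy)labda-8,13E-diene | O1[C@@H]2[C@H]1C(C)=C(CC/C(C)=C/CO[Si](c4ccccc4)(c4ccccc4)C(C)(C)C)[C@@]3(C)CCCC(C)(C)[C@H]23
F5 | step 13 | (5S,6S,7S,10S)-15-(tert-butyldiphenylsilyloxy)-6β-hydroxylabda-8,13E-dien-7α-yl (S)-2-methoxy-2-phenylacetate | O[C@@H]1[C@@H](OC(=O)[C@@H](OC)c3ccccc3)C(C)=C(CC/C(C)=C/CO[Si](c3ccccc3)(c3ccccc3)C(C)(C)C)[C@@]2(C)CCCC(C)(C)[C@H]12
F6 | step 13 | (5R,6R,7R,10R)-15-(tert-butyldiphenylsilyloxy)-6-hydroxylabda-8,13E-dien-7-yl (S)-2-methoxy-2-phenylacetate | O[C@H]1[C@H](OC(=O)[C@@H](OC)c3ccccc3)C(C)=C(CC/C(C)=C/CO[Si](c3ccccc3)(c3ccccc3)C(C)(C)C)[C@]2(C)CCCC(C)(C)[C@@H]12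
F7 | step 13 | (5S,6S,7S,10S)-15-(tert-butyldiphenylsilyloxy)labda-8,13E-diene-6β,7α-diol (single enantiomer) | O[C@@H]1[C@@H](O)C(C)=C(CC/C(C)=C/CO[Si](c3ccccc3)(c3ccccc3)C(C)(C)C)[C@@]2(C)CCCC(C)(C)[C@H]12
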